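**Plan**
Retrosynthesis (drimane numbering; ring A = C-1 to C-5 and C-10, ring B = C-5 to C-10): cut the aryl ether O–C-11 (umbelliferone), then C-9–C-11 and H–C-9 back to a C-9 ketone, then the angular CH3–C-10 bond, and last the two ring A bonds C-1–C-10 and C-3–C-4. This leaves acrylonitrile (C-1, C-2, C-3) and (S)-carvone (ring B, C-12, and the isopropenyl group as C-4/C-13/C-14).
Forward: ring B is bought; ring A is annulated onto it in one flask as a formal [3+3] process (two consecutive stages, no isolation); then the angular methyl, C-11 and the coumarin are attached and C-3 is unmasked.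
What makes the annulation possible: in ring A the C-3 carbonyl lies between the gem-dimethyl carbon C-4 and a CH2–CH2 pair ending at C-10, the neighbour of C-9. With C-9 as a ketone, C-10 is an enolate carbon (Michael donor towards C-1 of acrylonitrile). C-4 is the tertiary radical that H-atom transfer to an isopropenyl group gives, and the nitrile carbon C-3 is its acceptor.
Stereochemistry: C-5 is the stereocentre of (S)-carvone; C-10 is set by methylation of the bicyclic enolate anti to C-4 (cis ring fusion); C-9 by hydroboration from the convex face, which puts C-11 trans to the angular methyl.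

Key step: step 1

Remark on the chemistry: read from the SMILES, H-5 and CH3-10 are cis (cis-fused decalin) and the CH2OAr group on C-9 is trans to CH3-10 (cis to C-1); the route is laid out for this isomer.

**Step 1**
Reactants: 1 (S)-carvone [(5S)-2-methyl-5-(prop-1-en-2-yl)cyclohex-2-en-1-one]; 2 acrylonitrile
Product: 6 (4aS)-2,5,5-trimethyl-4a,5,8,8a-tetrahydronaphthalene-1,6(4H,7H)-dione (both C-8a epimers), via lithium dienolate 3 (not isolated), via Michael adduct 4 (not isolated), via ketimine 5 (not isolated)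
Conditions: LiN(SiMe3)2 (1.0 equiv), THF, −78 °C; 2 (1.0 equiv, slow addition), −78 °C; AcOH; volatiles removed; Fe(acac)3 (30 mol %), PhSiH3 (2.5 equiv), EtOH (0.02 M), 60 °C; then 1 M HCl, rt
Reagents that add atoms: water, O (oxygen of the C-3 ketone); LiN(SiMe3)2, [Li+].C[Si](C)(C)[N-][Si](C)(C)C (lithium of 3 only)
Why: Kinetic deprotonation of 1 at C-10 gives the cross-conjugated lithium dienolate 3, which adds to the β-carbon of acrylonitrile (Michael addition, bond C-1–C-10); the HN(SiMe3)2 set free on enolisation is expected to protonate the lithiated nitrile before it can add to C-7 of the enone. Under the iron hydride conditions an H atom is transferred to the CH2 end of the isopropenyl group, the tertiary C-4 radical adds to the nitrile carbon C-3 (bond C-3–C-4), and the iminyl radical is reduced to ketimine 5, which the acid hydrolyses to the C-3 ketone. The closest known reaction types are the cyanoethylation of kinetic ketone enolates and the Fe(acac)3/PhSiH3 HAT-initiated cyclisation of alkenyl nitriles to cyclic ketones, run here in one flask as a formal [3+3] annulation. Ring A closes 6-exo-dig, the only ring size open to the C-4 radical, since attack on the enone carbons would give three- or four-membered rings. C-5 is untouched and keeps the carvone configuration; C-10 forms as an epimer mixture, which does not matter because C-10 is enolised in step 3. The step needs HAT to the electron-rich 1,1-disubstituted alkene rather than to the enone, and cyclisation before the radical is reduced; the alkene substitution pattern and high dilution should secure both.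

**Step 2**
Reactants: 6 (4aS)-2,5,5-trimethyl-4a,5,8,8a-tetrahydronaphthalene-1,6(4H,7H)-dione
Product: 7 (4aS)-6,6-(ethylenedioxy)-2,5,5-trimethyl-4a,5,6,7,8,8a-hexahydronaphthalen-1(4H)-one
Conditions: (TMSOCH2)2 (1.5 equiv), TMSOTf (5 mol %), CH2Cl2, −78 to −20 °C
Reagents that add atoms: 1,2-bis(trimethylsilyloxy)ethane, C[Si](C)(C)OCCO[Si](C)(C)C
Why: Noyori ketalisation takes the saturated C-3 ketone and leaves the conjugated, doubly flanked C-9 ketone free; the protection is needed because the amide base of step 3 would otherwise enolise C-3 towards C-2.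

**Step 3**
Reactants: 7 (4aS)-6,6-(ethylenedioxy)-2,5,5-trimethyl-4a,5,6,7,8,8a-hexahydronaphthalen-1(4H)-one
Product: 9 (4aR,8aS)-6,6-(ethylenedioxy)-2,5,5,8a-tetramethyl-4a,5,6,7,8,8a-hexahydronaphthalen-1(4H)-one, via lithium enolate 8 (not isolated)
Conditions: LiN(i-Pr)2 (1.1 equiv), THF, −78 to −30 °C; MeI (3 equiv), DMPU, −78 °C to rt
Reagents that add atoms: iodomethane, CI; LiN(i-Pr)2, [Li+].CC(C)[N-]C(C)C (lithium of 8 only)
Why: Kinetic enolisation at the only α′ position (C-10) gives the cross-conjugated dienolate 8, and C-methylation (angular enolate alkylation) should occur on the face anti to the C-5–C-4 bond and its gem-dimethyl group, so that CH3 ends trans to C-4 and cis to H-5, i.e. the cis ring fusion, as in the anti alkylation of 6-substituted carvone enolates.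

**Step 4**
Reactants: 9 (4aR,8aS)-6,6-(ethylenedioxy)-2,5,5,8a-tetramethyl-4a,5,6,7,8,8a-hexahydronaphthalen-1(4H)-one
Product: 10 (4aS,8aS)-6,6-(ethylenedioxy)-2,5,5,8a-tetramethyl-1-methylidene-1,4,4a,5,6,7,8,8a-octahydronaphthalene
Conditions: Ph3PCH3Br (3 equiv), KOt-Bu (2.8 equiv), toluene, 90 °C
Reagents that add atoms: methyltriphenylphosphonium bromide, C[P+](c1ccccc1)(c1ccccc1)c1ccccc1.[Br-]
Why: Wittig methylenation under hot, salt-free conditions is the standard way to convert a hindered ketone without α′-hydrogen into its methylene compound; the ketal and both stereocentres are inert to the ylide.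

**Step 5**
Reactants: 10 (4aS,8aS)-6,6-(ethylenedioxy)-2,5,5,8a-tetramethyl-1-methylidene-1,4,4a,5,6,7,8,8a-octahydronaphthalene
Product: 12 [(1R,4aS,8aS)-6,6-(ethylenedioxy)-2,5,5,8a-tetramethyl-1,4,4a,5,6,7,8,8a-octahydronaphthalen-1-yl]methanol, via organoborane 11 (not isolated)
Conditions: 9-BBN (2 equiv), THF, 0 to 60 °C; then 3 M NaOH, 30% H2O2, 0 °C to rt
Reagents that add atoms: hydrogen peroxide, OO; 9-borabicyclo[3.3.1]nonane, B1C2CCCC1CCC2 (boron and ring of 11 only)
Why: Hydroboration–oxidation places boron on the terminal C-11 of the 1,1-disubstituted alkene and leaves the trisubstituted C-7=C-8 alkene; H should be delivered to C-9 from the convex face (that of CH3-10 and H-5), because ring A with C-1 and the C-4 substituent covers the other face of the cis-decalin, so C-11 ends cis to C-1 and trans to the angular methyl.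

**Step 6**
Reactants: 12 [(1R,4aS,8aS)-6,6-(ethylenedioxy)-2,5,5,8a-tetramethyl-1,4,4a,5,6,7,8,8a-octahydronaphthalen-1-yl]methanol; 13 umbelliferone (7-hydroxy-2H-chromen-2-one)
Product: 14 7-{[(1R,4aS,8aS)-6,6-(ethylenedioxy)-2,5,5,8a-tetramethyl-1,4,4a,5,6,7,8,8a-octahydronaphthalen-1-yl]methoxy}-2H-chromen-2-one
Conditions: PPh3 (1.5 equiv), DIAD (1.5 equiv), 13 (1.3 equiv), THF, 0 to 40 °C
Reagents that add atoms: none
Why: Mitsunobu etherification of a primary alcohol with an acidic phenol (pKa about 8) forms the O–C-11 bond at a CH2 group, so no stereocentre is touched.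

**Step 7**
Reactants: 14 7-{[(1R,4aS,8aS)-6,6-(ethylenedioxy)-2,5,5,8a-tetramethyl-1,4,4a,5,6,7,8,8a-octahydronaphthalen-1-yl]methoxy}-2H-chromen-2-one
Product: 15 7-{[(1R,4aS,8aS)-2,5,5,8a-tetramethyl-6-oxo-1,4,4a,5,6,7,8,8a-octahydronaphthalen-1-yl]methoxy}-2H-chromen-2-one (target)
Conditions: 1 M HCl, THF, rt
Reagents that add atoms: water, O
Why: Acid-catalysed acetal hydrolysis frees the C-3 ketone; the crowded dioxolane next to the gem-dimethyl carbon opens readily, while the coumarin lactone, the aryl ether and the trisubstituted alkene should tolerate dilute acid at room temperature.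

**Compound list**
1 | (S)-carvone, (5S)-2-methyl-5-(prop-1-en-2-yl)cyclohex-2-en-1-one | CC1=CC[C@H](C(C)=C)CC1=O | starting material
2 | acrylonitrile | C=CC#N | starting material
3 | lithium (3S)-6-methyl-3-(prop-1-en-2-yl)cyclohexa-1,5-dien-1-olate (not isolated) | CC1=CC[C@H](C(C)=C)C=C1[O-].[Li+] | intermediate
4 | 3-[(6S)-3-methyl-2-oxo-6-(prop-1-en-2-yl)cyclohex-3-en-1-yl]propanenitrile, both C-1 epimers (not isolated) | CC1=CC[C@H](C(C)=C)C(CCC#N)C1=O | intermediate
5 | (4aS)-6-imino-2,5,5-trimethyl-4a,5,6,7,8,8a-hexahydronaphthalen-1(4H)-one, both C-8a epimers (not isolated) | CC1=CC[C@@H]2C(C)(C)C(=N)CCC2C1=O | intermediate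
6 | (4aS)-2,5,5-trimethyl-4a,5,8,8a-tetrahydronaphthalene-1,6(4H,7H)-dione, both C-8a epimers | CC1=CC[C@@H]2C(C)(C)C(=O)CCC2C1=O | intermediate
7 | (4aS)-6,6-(ethylenedioxy)-2,5,5-trimethyl-4a,5,6,7,8,8a-hexahydronaphthalen-1(4H)-one, both C-8a epimers | CC1=CC[C@@H]2C(C)(C)C3(OCCO3)CCC2C1=O | intermediate
8 | lithium (4aS)-6,6-(ethylenedioxy)-2,5,5-trimethyl-4,4a,5,6,7,8-hexahydronaphthalen-1-olate (not isolated) | CC1=CC[C@@H]2C(C)(C)C3(OCCO3)CCC2=C1[O-].[Li+] | intermediate
9 | (4aR,8aS)-6,6-(ethylenedioxy)-2,5,5,8a-tetramethyl-4a,5,6,7,8,8a-hexahydronaphthalen-1(4H)-one | CC1=CC[C@@H]2C(C)(C)C3(OCCO3)CC[C@]2(C)C1=O | intermediate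
10 | (4aS,8aS)-6,6-(ethylenedioxy)-2,5,5,8a-tetramethyl-1-methylidene-1,4,4a,5,6,7,8,8a-octahydronaphthalene | CC1=CC[C@@H]2C(C)(C)C3(OCCO3)CC[C@]2(C)C1=C | intermediate
11 | 9-{[(1R,4aS,8aR)-6,6-(ethylenedioxy)-2,5,5,8a-tetramethyl-1,4,4a,5,6,7,8,8a-octahydronaphthalen-1-yl]methyl}-9-borabicyclo[3.3.1]nonane (not isolated) | CC1=CC[C@@H]2C(C)(C)C3(OCCO3)CC[C@]2(C)[C@@H]1CB1C2CCCC1CCC2 | intermediate
12 | [(1R,4aS,8aS)-6,6-(ethylenedioxy)-2,5,5,8a-tetramethyl-1,4,4a,5,6,7,8,8a-octahydronaphthalen-1-yl]methanol | CC1=CC[C@@H]2C(C)(C)C3(OCCO3)CC[C@]2(C)[C@@H]1CO | intermediate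
13 | umbelliferone, 7-hydroxy-2H-chromen-2-one | Oc1ccc2ccc(=O)oc2c1 | starting material
14 | 7-{[(1R,4aS,8aS)-6,6-(ethylenedioxy)-2,5,5,8a-tetramethyl-1,4,4a,5,6,7,8,8a-octahydronaphthalen-1-yl]methoxy}-2H-chromen-2-one | CC1=CC[C@@H]2C(C)(C)C3(OCCO3)CC[C@]2(C)[C@@H]1COc1ccc2ccc(=O)oc2c1 | intermediate
15 | 7-{[(1R,4aS,8aS)-2,5,5,8a-tetramethyl-6-oxo-1,4,4a,5,6,7,8,8a-octahydronaphthalen-1-yl]methoxy}-2H-chromen-2-one | CC1=CC[C@@H]2C(C)(C)C(=O)CC[C@]2(C)[C@@H]1COc1ccc2ccc(=O)oc2c1 | target

**Step count and risks**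
Total steps: 7. Longest linear sequence: 7 steps (from 1).

Step 1 (key step). What may go wrong: in the first stage the metalated nitrile may react on (a second, intramolecular conjugate addition to C-7 of the enone, or double cyanoethylation); in the second stage the tertiary radical may be reduced before the slow 6-exo-dig closure onto the nitrile. The fallback sets out from 1 and comes back at 6. The lithium dienolate 3 (made with LiN(i-Pr)2) is C-alkylated with 2-(2-iodoethyl)-1,3-dioxolane (THF–DMPU, −78 to 0 °C) to give (5S)-6-[2-(1,3-dioxolan-2-yl)ethyl]-2-methyl-5-(prop-1-en-2-yl)cyclohex-2-en-1-one F1; an alkyl iodide leaves no carbanion behind, so no second conjugate addition is possible. Dilute aqueous acid in THF gives 3-[(6S)-3-methyl-2-oxo-6-(prop-1-en-2-yl)cyclohex-3-en-1-yl]propanal F2, whose carbonyl group is a much faster radical acceptor than a nitrile. The same Fe(acac)3/PhSiH3 conditions (HAT-initiated alkene–carbonyl cyclisation) should give (4aS)-6-hydroxy-2,5,5-trimethyl-4a,5,6,7,8,8a-hexahydronaphthalen-1(4H)-one F3, and Dess–Martin oxidation returns 6.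

Step 3. What may go wrong: insufficient facial selectivity in the angular methylation (trans-fused epimer), or deprotonation at the γ position C-6 followed by methylation at C-8. The fallback sets out from 4 (isolated by working up step 1 after its first stage) and comes back at 9; it sets the quaternary centre on the monocycle, where the isopropenyl group alone controls the face. LiN(i-Pr)2 gives lithium (3R)-2-(2-cyanoethyl)-6-methyl-3-(prop-1-en-2-yl)cyclohexa-1,5-dien-1-olate F4, and iodomethane enters anti to the isopropenyl group to give 3-[(1S,6R)-1,3-dimethyl-2-oxo-6-(prop-1-en-2-yl)cyclohex-3-en-1-yl]propanenitrile F5, in which the cyanoethyl chain is cis to the isopropenyl group. Fe(acac)3/PhSiH3 in EtOH closes ring A to (4aR,8aS)-6-imino-2,5,5,8a-tetramethyl-4a,5,6,7,8,8a-hexahydronaphthalen-1(4H)-one F6, which aqueous HCl hydrolyses to the cis-fused (4aR,8aS)-2,5,5,8a-tetramethyl-4a,5,8,8a-tetrahydronaphthalene-1,6(4H,7H)-dione F7. Ketalisation as in step 2 gives 9.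

Step 5. What may go wrong: poor facial selectivity in the delivery of H to C-9, giving the C-9 epimer. The fallback sets out from 9 and comes back at 12; it makes C-9 an epimerisable centre instead of one fixed by a single kinetic event. Wittig reaction with the ylide from (methoxymethyl)triphenylphosphonium chloride and KOt-Bu gives (4aS,8aS)-6,6-(ethylenedioxy)-1-(methoxymethylidene)-2,5,5,8a-tetramethyl-1,4,4a,5,6,7,8,8a-octahydronaphthalene F8. Brief hydrolysis with aqueous oxalic acid at 0 °C (kinetic protonation at C-9) gives (1R,4aS,8aS)-6,6-(ethylenedioxy)-2,5,5,8a-tetramethyl-1,4,4a,5,6,7,8,8a-octahydronaphthalene-1-carbaldehyde F9. The unwanted C-9 epimer can be separated and recycled through its dienolate (LiN(SiMe3)2, then AcOH at −78 °C). NaBH4 in MeOH reduces F9 to 12.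

**Further compounds**
F1 | step 1 | (5S)-6-[2-(1,3-dioxolan-2-yl)ethyl]-2-methyl-5-(prop-1-en-2-yl)cyclohex-2-en-1-one, both C-6 epimers | CC1=CC[C@H](C(C)=C)C(CCC2OCCO2)C1=O
F2 | step 1 | 3-[(6S)-3-methyl-2-oxo-6-(prop-1-en-2-yl)cyclohex-3-en-1-yl]propanal, both C-1 epimers | CC1=CC[C@H](C(C)=C)C(CCC=O)C1=O
F3 | step 1 | (4aS)-6-hydroxy-2,5,5-trimethyl-4a,5,6,7,8,8a-hexahydronaphthalen-1(4H)-one, C-6 and C-8a epimers | CC1=CC[C@@H]2C(C)(C)C(O)CCC2C1=O
F4 | step 3 | lithium (3R)-2-(2-cyanoethyl)-6-methyl-3-(prop-1-en-2-yl)cyclohexa-1,5-dien-1-olate | CC1=CC[C@H](C(C)=C)C(CCC#N)=C1[O-].[Li+]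
F5 | step 3 | 3-[(1S,6R)-1,3-dimethyl-2-oxo-6-(prop-1-en-2-yl)cyclohex-3-en-1-yl]propanenitrile | CC1=CC[C@H](C(C)=C)[C@](C)(CCC#N)C1=O
F6 | step 3 | (4aR,8aS)-6-imino-2,5,5,8a-tetramethyl-4a,5,6,7,8,8a-hexahydronaphthalen-1(4H)-one | CC1=CC[C@@H]2C(C)(C)C(=N)CC[C@]2(C)C1=O
F7 | step 3 | (4aR,8aS)-2,5,5,8a-tetramethyl-4a,5,8,8a-tetrahydronaphthalene-1,6(4H,7H)-dione | CC1=CC[C@@H]2C(C)(C)C(=O)CC[C@]2(C)C1=O
F8 | step 5 | (4aS,8aS)-6,6-(ethylenedioxy)-1-(methoxymethylidene)-2,5,5,8a-tetramethyl-1,4,4a,5,6,7,8,8a-octahydronaphthalene, E/Z mixture | CC1=CC[C@@H]2C(C)(C)C3(OCCO3)CC[C@]2(C)C1=COC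
F9 | step 5 | (1R,4aS,8aS)-6,6-(ethylenedioxy)-2,5,5,8a-tetramethyl-1,4,4a,5,6,7,8,8a-octahydronaphthalene-1-carbaldehyde | CC1=CC[C@@H]2C(C)(C)C3(OCCO3)CC[C@]2(C)[C@@H]1C=O
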